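Assumption: the target SMILES has no stereocentre and no stereogenic double bond, so the compound is achiral and "single enantiomer" calls for no stereocontrol.

**Retrosynthetic overview**
- Last step: the free acid is released from a tert-butyl ester, leaving the depside ester intact.
- Key disconnection: the aryl C–O bond of the depside, not the usual acyl C–O bond. The hindered 2,4-dimethoxy-6-pentylbenzoic acid acts as an O-nucleophile in a copper-catalysed oxidative coupling with an arylboronic acid.
- The arylboronic acid comes from sterically controlled iridium-catalysed C–H borylation of tert-butyl 2-methoxy-6-propylbenzoate, itself made by lateral lithiation and ethylation of the 6-methyl ester.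
- The acid fragment comes from olivetol dimethyl ether by bromination, Br–Li exchange and carboxylation.
- No ring is formed: ring A (dimethoxy-pentyl) and ring B (methoxy-propyl) are bought as benzenes and joined in the second-to-last step.

**Route**

Step 1
Reactants: 1 1,3-dimethoxy-5-pentylbenzene
Product: 2 2-bromo-1,5-dimethoxy-3-pentylbenzene
Conditions: NBS (1.0 equiv), MeCN, 0 °C to rt
Reagents that add atoms: N-bromosuccinimide, O=C1CCC(=O)N1Br
Why: Electrophilic aromatic bromination by NBS goes to the ring position between the pentyl group and a methoxy group, which is para to the other methoxy group, because the alternative site between the two methoxy groups is only ortho-activated and more crowded, as is well established for 5-alkylresorcinol dimethyl ethers.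

Step 2
Reactants: 2 2-bromo-1,5-dimethoxy-3-pentylbenzene
Product: 5 2,4-dimethoxy-6-pentylbenzoic acid, via aryllithium 3 (not isolated), via lithium carboxylate 4 (not isolated)
Conditions: n-BuLi (1.05 equiv), THF, −78 °C; CO2 (dry gas), −78 °C to rt; aq HCl work-up
Reagents that add atoms: carbon dioxide, O=C=O
Why: Bromine–lithium exchange at −78 °C is much faster than deprotonation between the methoxy groups and places lithium exactly on the brominated carbon, and the aryllithium is then carboxylated by CO2 and protonated on acidic work-up.

Step 3
Reactants: 6 2-methoxy-6-methylbenzoic acid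
Product: 7 tert-butyl 2-methoxy-6-methylbenzoate
Conditions: tert-butyl 2,2,2-trichloroacetimidate (2 equiv), BF3·OEt2 (cat), CH2Cl2/cyclohexane, rt
Reagents that add atoms: tert-butyl 2,2,2-trichloroacetimidate, CC(C)(C)OC(=N)C(Cl)(Cl)Cl
Why: Acid-catalysed tert-butylation with the trichloroacetimidate alkylates the carboxyl oxygen (tert-butyl cation transfer) instead of requiring attack at the carbonyl carbon, so the two ortho substituents do not hinder ester formation.

Step 4
Reactants: 7 tert-butyl 2-methoxy-6-methylbenzoate
Product: 9 tert-butyl 2-methoxy-6-propylbenzoate, via benzylic lithium species 8 (not isolated)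
Conditions: LiN(iPr)2 (1.2 equiv), THF, −78 °C, 1 h; EtI (1.5 equiv), −78 °C to 0 °C
Reagents that add atoms: iodoethane, CCI
Why: Lateral (benzylic) lithiation of an ortho-toluate: LiN(iPr)2 removes a proton from the methyl group to give a benzylic anion stabilised by the adjacent ester, which is alkylated by iodoethane in an SN2 reaction to extend methyl to propyl, while the bulky tert-butyl ester resists self-condensation.

Step 5
Reactants: 9 tert-butyl 2-methoxy-6-propylbenzoate
Product: 11 [4-(tert-butoxycarbonyl)-3-methoxy-5-propylphenyl]boronic acid, via pinacol boronate 10 (not isolated)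
Conditions: [Ir(OMe)(cod)]2 (1.5 mol%), 4,4'-di-tert-butyl-2,2'-bipyridine (3 mol%), B2pin2 (0.6 equiv), THF, 80 °C; then NaIO4 (3 equiv), NH4OAc (3 equiv), acetone/H2O, rt
Reagents that add atoms: bis(pinacolato)diboron, CC1(C)OB(OC1(C)C)B1OC(C)(C)C(C)(C)O1; water, O
Why: Iridium-catalysed aromatic C–H borylation is governed by sterics and takes the only ring C–H with no ortho substituent, the one para to the ester and meta to both methoxy and propyl, after which periodate cleaves the pinacol oxidatively and frees the boronic acid.

Step 6
Reactants: 5 2,4-dimethoxy-6-pentylbenzoic acid; 11 [4-(tert-butoxycarbonyl)-3-methoxy-5-propylphenyl]boronic acid (2 equiv)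
Product: 12 tert-butyl 4-[(2,4-dimethoxy-6-pentylbenzoyl)oxy]-2-methoxy-6-propylbenzoate
Conditions: Cu(OTf)2 (40 mol%), urea (1 equiv), EtOAc, air, 60 °C
Reagents that add atoms: none
Why: Chan–Lam-type copper-catalysed aerobic C–O coupling: the carboxylate of 5 binds divalent copper, the aryl group of 11 is transmetalated from boron, and reductive elimination from a trivalent copper aryl carboxylate forms the aryl–oxygen bond, so the hindered acid reacts as an oxygen nucleophile and its blocked carbonyl carbon never has to be attacked.

Step 7
Reactants: 12 tert-butyl 4-[(2,4-dimethoxy-6-pentylbenzoyl)oxy]-2-methoxy-6-propylbenzoate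
Product: 13 4-[(2,4-dimethoxy-6-pentylbenzoyl)oxy]-2-methoxy-6-propylbenzoic acid
Conditions: TFA/CH2Cl2 (1:4), 0 °C to rt; evaporate, recrystallise
Reagents that add atoms: none
Why: Acidolysis of the tert-butyl ester by alkyl–oxygen cleavage (loss of the tert-butyl cation as 2-methylpropene) frees the acid without touching the aryl ester or the methyl ethers, and ring tert-butylation is disfavoured because every free ring position is flanked by two substituents.

**Compound list**
1 | 1,3-dimethoxy-5-pentylbenzene (olivetol dimethyl ether) | CCCCCc1cc(OC)cc(OC)c1 | starting material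
2 | 2-bromo-1,5-dimethoxy-3-pentylbenzene | CCCCCc1cc(OC)cc(OC)c1Br | intermediate
3 | (2,4-dimethoxy-6-pentylphenyl)lithium | [Li]c1c(CCCCC)cc(OC)cc1OC | intermediate
4 | lithium 2,4-dimethoxy-6-pentylbenzoate | CCCCCc1cc(OC)cc(OC)c1C(=O)[O-].[Li+] | intermediate
5 | 2,4-dimethoxy-6-pentylbenzoic acid | CCCCCc1cc(OC)cc(OC)c1C(=O)O | intermediate
6 | 2-methoxy-6-methylbenzoic acid | COc1cccc(C)c1C(=O)O | starting material
7 | tert-butyl 2-methoxy-6-methylbenzoate | COc1cccc(C)c1C(=O)OC(C)(C)C | intermediate
8 | {[2-(tert-butoxycarbonyl)-3-methoxyphenyl]methyl}lithium | [Li]Cc1cccc(OC)c1C(=O)OC(C)(C)C | intermediate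
9 | tert-butyl 2-methoxy-6-propylbenzoate | CCCc1cccc(OC)c1C(=O)OC(C)(C)C | intermediate
10 | tert-butyl 2-methoxy-6-propyl-4-(4,4,5,5-tetramethyl-1,3,2-dioxaborolan-2-yl)benzoate | CCCc1cc(B2OC(C)(C)C(C)(C)O2)cc(OC)c1C(=O)OC(C)(C)C | intermediate
11 | [4-(tert-butoxycarbonyl)-3-methoxy-5-propylphenyl]boronic acid | CCCc1cc(B(O)O)cc(OC)c1C(=O)OC(C)(C)C | intermediate
12 | tert-butyl 4-[(2,4-dimethoxy-6-pentylbenzoyl)oxy]-2-methoxy-6-propylbenzoate | CCCCCc1cc(OC)cc(OC)c1C(=O)Oc1cc(CCC)c(C(=O)OC(C)(C)C)c(OC)c1 | intermediate
13 | 4-[(2,4-dimethoxy-6-pentylbenzoyl)oxy]-2-methoxy-6-propylbenzoic acid | CCCCCc1cc(OC)cc(OC)c1C(=O)Oc1cc(CCC)c(C(=O)O)c(OC)c1 | target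

**Step count and risks**

Total step count: 7. Longest linear sequence: 5 steps (steps 3 to 7, from 6 to 13); steps 1 and 2 form the second branch.

First risk, step 6 (copper-catalysed aryl–oxygen coupling). The boronic acid may be lost to protodeboronation or phenol formation, and adventitious TfOH from Cu(OTf)2 may attack the tert-butyl ester. The fallback gives up the aryl C–O disconnection and returns to acyl transfer. It sets out from boronic acid 11, which aqueous H2O2 in THF converts by ipso-hydroxylation into tert-butyl 4-hydroxy-2-methoxy-6-propylbenzoate F1. F1 is then acylated by acid 5 under Steglich conditions (DCC, catalytic DMAP, CH2Cl2, rt), and the route is rejoined at ester 12.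

Second risk, step 5 (C–H borylation and release of the boronic acid). Some borylation next to the small methoxy group is possible, and the free boronic acid may be impure after periodate cleavage. The fallback changes what is isolated and how it is purified. It sets out from the crude pinacol boronate 10, which aqueous KHF2 in MeOH converts into potassium [4-(tert-butoxycarbonyl)-3-methoxy-5-propylphenyl]trifluoroborate F2. This salt is recrystallised from acetone/Et2O, which removes regioisomers and pinacol. Stirring F2 with silica gel in EtOAc/water hydrolyses it to boronic acid 11, where the route is rejoined.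

Third risk, step 4 (lateral lithiation and ethylation). Deprotonation may be incomplete, the product may be ethylated twice, or the benzylic anion may attack the ester. The fallback moves the C–C bond formation to the free acid, where no ester electrophile is present. It sets out from acid 6, which LiN(iPr)2 (2.2 equiv, THF, −78 to 0 °C) turns into the dianion lithium 2-(lithiomethyl)-6-methoxybenzoate F3. Iodoethane alkylates only the carbanion to give lithium 2-methoxy-6-propylbenzoate F4, and acidic work-up gives 2-methoxy-6-propylbenzoic acid F5. Tert-butylation of F5 with tert-butyl 2,2,2-trichloroacetimidate and catalytic BF3·OEt2, as in step 3, rejoins the route at 9.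

**Further compounds**
F1 | step 6 | tert-butyl 4-hydroxy-2-methoxy-6-propylbenzoate | CCCc1cc(O)cc(OC)c1C(=O)OC(C)(C)C
F2 | step 5 | potassium [4-(tert-butoxycarbonyl)-3-methoxy-5-propylphenyl]trifluoroborate | CCCc1cc([B-](F)(F)F)cc(OC)c1C(=O)OC(C)(C)C.[K+]
F3 | step 4 | lithium 2-(lithiomethyl)-6-methoxybenzoate | [Li]Cc1cccc(OC)c1C(=O)[O-].[Li+]
F4 | step 4 | lithium 2-methoxy-6-propylbenzoate | CCCc1cccc(OC)c1C(=O)[O-].[Li+]
F5 | step 4 | 2-methoxy-6-propylbenzoic acid | CCCc1cccc(OC)c1C(=O)O
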